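Answer 4 questions, and start each from the early readings of the runs.

| setting | theta | gamma | zeta | alpha | beta |
|---|---|---|---|---|---|
| starting material | 300 mM | 300 mM | 300 mM | 900 mM | 300 mM |
| coupling partner | 600 mM | 1800 mM | 600 mM | 600 mM | 300 mM |
| catalyst | 1.50 mM | 1.50 mM | 4.50 mM | 1.50 mM | 3.00 mM |
| time |  |  |  |  | 8.5 min |

| theta run: time / min | theta run: [product] / mM | gamma run: time / min | gamma run: [product] / mM | zeta run: time / min | zeta run: [product] / mM | alpha run: time / min | alpha run: [product] / mM |
|---|---|---|---|---|---|---|---|
| 0.31 | 4.1 | 0.31 | 5.3 | 0.31 | 13.0 | 0.31 | 5.9 |
| 0.92 | 14.8 | 0.92 | 17.2 | 0.92 | 35.9 | 0.92 | 17.4 |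
| 1.8 | 27.1 | 1.8 | 33.6 | 1.8 | 66.7 | 1.8 | 33.9 |
| 2.8 | 41.3 | 2.8 | 51.4 | 2.8 | 99.5 | 2.8 | 50.9 |
| 4.0 | 60.9 | 4.0 | 74.7 | 4.0 | 130.8 | 4.0 | 72.3 |
| 5.4 | 79.3 | 5.4 | 100.0 | 5.4 | 161.4 | 5.4 | 96.4 |
| 6.9 | 98.9 | 6.9 | 127.8 | 6.9 | 188.7 | 6.9 | 123.4 |
| 8.5 | 120.0 | 8.5 | 155.5 | 8.5 | 212.3 | 8.5 | 153.7 |

(standard deviation of a reading: 0.9 mM)

* the power of [coupling partner] that the first rate follows, about the charge of the theta run; measure it at two percent of starting material made into product
* the power of [starting material] that the first rate follows, about the charge of the theta run; measure it at two percent of starting material made into product (one fixed amount of product, the same in the runs compared)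
* product in the beta run at 8.5 min, as a share of the starting material charged
* which of these the readings show (an uncatalysed path runs beside / the second partner kills the catalyst / the catalyst rests as a dimer / the catalyst dies in pairs / the substrate kills the catalyst)

- Overall: starting material + coupling partner -> product, with catalyst as catalyst.
- Constant volume, constant temperature.
- The analysis sees a species whether free or bound.
- "The second partner" is coupling partner.
- An order is taken over about fifteen percent of the charge, up and down.

Work in logarithms: an order is the logarithm of the rate ratio over the logarithm of the charge ratio. Take each rate ratio as a reading, from the product at 1.8 min, where the theta run shows 27.1 mM against a scatter of 0.9 mM. Turn the coupling partner first. A first-order step would raise the rate by the charge ratio of 3.00, but the gamma run gives 1.24 times the theta product, a slope of 0.196. Turn the starting material next. A first-order step would again follow the charge ratio, 3.00, and the alpha run gives 1.25 times, a slope of 0.204. Turn the catalyst last. By hand the rate follows it one to one, yet the zeta run gives 2.46 times, less than the charge ratio, a slope of 0.820. The shortfall stands as early as 0.92 min, where the zeta run reads 35.9 mM against 14.8 mM in the theta run, so I read it as a resting dimer, not as a death.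

Now reckon for myself. Let working catalyst go with the rate, free catalyst with the rate over [starting material][coupling partner], and the dimer with the square of free catalyst. At fixed [starting material] and [coupling partner], the catalyst charge ratio then equals the rate ratio times the working share plus the squared rate ratio times the dimer share. The readings of the theta and zeta runs give the parked share, the fraction of the theta catalyst held in this resting state: 0.150. Differentiating gives each partner a local order of 0.261, above the slope read over the wider step of the gamma run.

Take the beta run to its middle, at 60.0 mM of product. There [starting material][coupling partner] stands at 0.320 of the theta charge, and the catalyst charge at 2.00 times. The same balance, starting from the theta rate of 15.1 mM/min as read, gives 13.8 mM/min. Over 8.5 min that makes 39.0% of the charge.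

The forecast says 0.22 for the coupling partner, 0.22 for the starting material, 48% for the beta run, and the catalyst dies in pairs: “Loss that grows with catalyst concentration points to paired death”. Its share, above mine, is what a power law gives.

The simulation gives 0.29, 0.27, 40.5%, and the catalyst rests as a dimer.

    catalyst + starting material ⇌ catalyst-substrate complex, settled at all times (1.600 /M)
    catalyst-substrate complex + coupling partner ⇌ ternary complex, settled at all times (61.00 /M)
    ternary complex → product + catalyst (13.08 /min)
    2 catalyst ⇌ resting dimer, settled at all times (18100 /M)

Take the dimer out of the beta run and its product rises from 40.5% to 72.8%. Carry the parked share there: by the balance, at mid-course it scales to 61.2% of the beta catalyst. Carry it also to the theta charge, where it puts the local order at 0.261. Take the dimer out at that charge and the order in starting material falls from 0.27 to 0.056, a change of −0.21.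

(The data are simulated on assumed constants.)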